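The ratio of reagent to substrate charged ran from 0.300 in amber to 2.40 in blue, and I wanted one quantity that would carry across that range.

| flask | substrate | reagent | catalyst | remark | time |
|---|---|---|---|---|---|
| Wednesday's | 0.050 M (fed, over 12 h) | 0.012 M | 2.5 mM | run made earlier; the fed solution adds 0.25 times the starting volume |  |
| Tuesday's | 0.050 M (fed, over 12 h) | 0.074 M | 2.5 mM | run made earlier; the fed solution adds 0.25 times the starting volume |  |
| amber | 0.050 M (fed, over 12 h) | 0.0150 M | 2.5 mM | the fed solution adds 0.25 times the starting volume | 3.0 d |
| red | 0.050 M (fed, over 12 h) | 0.0300 M | 2.5 mM | the fed solution adds 0.25 times the starting volume | 3.0 d |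
| green | 0.050 M (fed, over 12 h) | 0.0600 M | 2.5 mM | the fed solution adds 0.25 times the starting volume | 3.0 d |
| blue | 0.050 M (fed, over 12 h) | 0.120 M | 2.5 mM | the fed solution adds 0.25 times the starting volume | 3.0 d |

| run | time / d | target / % | substrate / % |
|---|---|---|---|
| Wednesday's | 0.625 | 2 | 97 |
| Wednesday's | 1.25 | 7 | 91 |
| Wednesday's | 1.67 | 8 | 91 |
| Wednesday's | 2.50 | 10 | 87 |
| Wednesday's | 3.00 | 11 | 85 |
| Tuesday's | 0.250 | 5 | 45 |
| Tuesday's | 0.417 | 9 | 73 |
| Tuesday's | 0.833 | 21 | 72 |
| Tuesday's | 1.67 | 31 | 52 |
| Tuesday's | 3.00 | 34 | 37 |

(each reading ± 2 percentage points)

- charges are per starting volume, the dose included; the dosed solution carries all of it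
- "hardly changes" means that all values lie within two and a half points (for a concentration: within two and a half percent of the largest)
- percentages count the whole charge, also what has not yet gone in

- amount of target at the end, in percent of the substrate charged for amber, red, green, blue, in this order
- the course of these numbers from the first flask to the last (hardly changes / rises all the way / falls all the way / falls, then rises / rises, then falls)

In both earlier runs target plus substrate sagged below the charge, so I assumed that target goes on to something else and takes a second reagent with it. Reagent spent per substrate charged is then the substrate lost plus the part of that loss no longer standing as target. For Tuesday's run at 3.00 d this was 0.920, against 1.48 charged. That gives the spent share, the part of the reagent's charge used on substrate and target by the end: 62.2 %. Wednesday's run gave 79.2 %, but that figure is coarser, because the scatter of 2 percentage points counts against a smaller charge, so I carried Tuesday's.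

I took the two steps as equally fast, so that target equals the exposure divided by exp(exposure), where exposure is reckoned per substrate charged. This peaks at an exposure of one.

In the lean extreme, substrate plus target stays whole, the reagent falls pseudo-first-order, and its spent share holds at any charge. Exposure is then the spent share times the ratio. That gave 0.186 and 15.4 % target for amber, 0.373 and 25.7 % for red, and 0.746 and 35.4 % for green. The formula stands 2.7 points above Tuesday's reading, so I held it high near the peak.

In the rich extreme, the reagent stays at its charge. For blue this gave an exposure of 2.33 and 22.7 % target, while the lean version gave 1.49 and 33.6 %. I placed blue between these two figures, since I expected both its substrate plus target to shrink and its reagent to fall. On the lean reckoning green stood below the peak and blue beyond it, and blue showed less target than green in either version, so I expected a rise and then a fall.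

The forecast read 15 %, 25 %, 32 % and 26 %, rises, then falls, holding that “Tuesday's end point fits a second step about 1.2 times as fast as the first”, and it stood 3.4 points under my lean figure for green.

The flasks gave 15.3 %, 24.7 %, 32.3 % and 26.3 %: rises, then falls.

    reagent + target → over-reaction product B (k = 0.870 M⁻¹ h⁻¹)
    reagent ⇌ dormant form (K = 0.830, k = 0.380 h⁻¹)
    substrate + reagent + catalyst ⇌ target + catalyst, rate k3*[substrate]*[reagent]*[catalyst] forward; the back reaction follows from the equilibrium constant (K = 270 M⁻¹, k = 410 M⁻² h⁻¹)
    target → over-reaction product A (k = 9.60 × 10⁻⁵ h⁻¹)

In amber at 1.09 d, the forward half-life of reagent was 0.076 d by its loss to the dormant form and 0.96 d by the making of target, a forward rate ratio, making over loss, of 0.079, and amber's spent share, counted as substrate lost plus over-reaction product B, came to 64.7 % at 3.00 d, beside the 62.2 % from Tuesday's run. In blue the same count gave 56.1 %, with 54.1 % of the substrate charged standing as over-reaction product B at 3.00 d.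

The data were generated by integration for an exercise; noise was put on by code.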